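**Assumption:** the target is the free acid as drawn (C23H31ClO8). The anomeric configuration of 1 is irrelevant, because C1 is removed in step 2. The Wittig Z/E isomers in step 14 are separable.

## Retrosynthetic overview
1. Target ⇐ global desilylation/ester cleavage ⇐ C13–OH/C1′–CO2H Yamaguchi macrolactonisation (ring closed last).
2. Seco-acid ⇐ Ni/photoredox decarboxylative C(sp3)–C(sp2) coupling (C9–C8 bond) of a sugar-derived NHPI ester with a malate-derived gem-dichloroalkene. This forms the Z-chlorovinyl group by stereoretentive mono-coupling.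
3. Sugar half from D-glucurono-6,3-lactone, which already holds the C3/C4/C5 stereotriad, the closed THF ring and C6 at acid level. The glycal is alkylated at C1 (2-deoxy, anti to the lactone), then lactol Wittig and cross-metathesis build the E-trisubstituted side chain.
4. Malate half: (R)-malic acid → α-hydroxy methyl ketone → Z-selective Wittig → dichloro-olefination. Ring order: THF (pre-formed, C1 alkylated) → Z-vinyl chloride (acyclic coupling) → 14-membered lactone.

## Route

**Step 1**
Reactants: 1 D-glucurono-6,3-lactone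
Product: 2 1,2-O-thiocarbonyl-α-D-glucofuranurono-6,3-lactone
Conditions: TCDI, DMAP (cat.), MeCN, 50 °C
Reagents that add atoms: 1,1′-thiocarbonyldiimidazole, S=C(n1ccnc1)n1ccnc1
Why: The cis-1,2-diol gives the 5-membered thionocarbonate (diol → thionocarbonate); C5–OH is left free and no new stereocentre is made.

**Step 2**
Reactants: 2
Product: 3 furanoid glycal lactone (1,4-anhydro-2-deoxy-D-arabino-hex-1-enofuranurono-6,3-lactone, 5-OH free)
Conditions: P(OMe)3 (neat), 110 °C
Reagents that add atoms: none
Why: Corey–Winter olefination removes the C1/C2 oxygens with loss of CO2 and S=P(OMe)3, giving the 2-deoxy glycal; C3, C4 and C5 are untouched.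

**Step 3**
Reactants: 3
Product: 4 5-O-TBS glycal lactone
Conditions: TBSOTf, 2,6-lutidine, CH2Cl2, −78 °C
Reagents that add atoms: TBSOTf, CC(C)(C)[Si](C)(C)OS(=O)(=O)C(F)(F)F
Why: Non-basic silylation of the only free OH avoids epimerisation at C5, which is α to the lactone carbonyl.

**Step 4**
Reactants: 4; 5 tert-butyl acrylate
Product: 6 tert-butyl 3-(5-O-TBS-2-deoxy-α-D-arabino-hexofuranurono-6,3-lactone-1-C-yl)propanoate
Conditions: Fe(acac)3 (0.3 equiv), PhSiH3 (2 equiv), 5 (3 equiv), iPrOH, 40 °C
Reagents that add atoms: none (PhSiH3 supplies H only)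
Why: Fe–H hydrogen-atom transfer (Mukaiyama–Baran olefin cross-coupling) puts H on C2 and gives the α-oxy C1 radical, which adds to the acrylate (Giese). Attack occurs on the convex face anti to the cis-fused lactone, so the chain at C1 is trans to O3 and C5, as in the target.

**Step 5**
Reactants: 6
Product: 7 lactol (6-hydroxy, C6 epimer mixture)
Conditions: DIBAL-H (1.05 equiv), CH2Cl2, −78 °C; Rochelle salt work-up
Reagents that add atoms: none
Why: The strained bicyclic lactone is reduced faster than the hindered tert-butyl ester, giving the C6 aldehyde level without touching any stereocentre.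

**Step 6**
Reactants: 7
Product: 8 tert-butyl 3-[4-hydroxy-5-(1-TBSO-allyl)tetrahydrofuran-2-yl]propanoate (2,5-trans, 3,4-cis)
Conditions: Ph3P+CH3 Br−, KOtBu (3 equiv each), THF, 0 °C → rt
Reagents that add atoms: methylenetriphenylphosphorane, C=P(c1ccccc1)(c1ccccc1)c1ccccc1
Why: The lactol opens to the α-silyloxy aldehyde, which undergoes Wittig methylenation, freeing 3-OH and leaving C5 (the D-gluco carbinol) unchanged.

**Step 7**
Reactants: 9 3-methylbut-3-enoic acid
Product: 10 2-(trimethylsilyl)ethyl 3-methylbut-3-enoate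
Conditions: TMS-ethanol, EDC·HCl, DMAP, CH2Cl2, 0 °C → rt
Reagents that add atoms: 2-(trimethylsilyl)ethanol, C[Si](C)(C)CCO
Why: Steglich esterification gives an ester that is later removed by fluoride together with the TBS group.

**Step 8**
Reactants: 8; 10
Product: 11 E-trisubstituted side-chain alkene
Conditions: Hoveyda–Grubbs II (5 mol %), 10 (5 equiv), CH2Cl2, 40 °C
Reagents that add atoms: none (ethylene is lost)
Why: Cross-metathesis of a terminal allylic silyl ether with a 1,1-disubstituted alkene gives the thermodynamic E-alkene; no stereocentre is altered.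

**Step 9**
Reactants: 11
Product: 12 carboxylic acid (tert-butyl ester removed)
Conditions: TMSOTf (4 equiv), 2,6-lutidine (6 equiv), CH2Cl2, 0 °C; then MeOH/aq. NaH2PO4
Reagents that add atoms: none
Why: TMSOTf/lutidine cleaves tert-butyl esters via silyl esters under non-protic conditions, so the allylic TBS ether and TMSE ester survive.

**Step 10**
Reactants: 12
Product: 13 NHPI ester
Conditions: NHPI, DIC, DMAP (5 mol %), CH2Cl2, 0 °C → rt
Reagents that add atoms: N-hydroxyphthalimide, ON1C(=O)c2ccccc2C1=O
Why: Carbodiimide coupling gives the redox-active ester; the free 3-OH is less acidic and slower to acylate than NHPI.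

**Step 11**
Reactants: 14 (R)-malic acid
Product: 15 (R)-(2,2-dimethyl-5-oxo-1,3-dioxolan-4-yl)acetic acid
Conditions: 2,2-dimethoxypropane, TsOH·H2O (cat.), acetone, 40 °C
Reagents that add atoms: 2,2-dimethoxypropane, COC(C)(C)OC
Why: Acetonide formation masks the α-hydroxy acid and leaves the β-CO2H free; the malate stereocentre (becomes Ca, 3′-OAc) is untouched.

**Step 12**
Reactants: 15
Product: 16 tert-butyl ester of 15
Conditions: Boc2O, tBuOH, DMAP, rt
Reagents that add atoms: di-tert-butyl dicarbonate, CC(C)(C)OC(=O)OC(=O)OC(C)(C)C; tert-butanol, CC(C)(C)O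
Why: This is the standard tert-butyl ester synthesis, with no reaction at the stereocentre.

**Step 13**
Reactants: 16
Product: 17 tert-butyl (R)-3-hydroxy-4-oxopentanoate
Conditions: Me2CuLi (2.5 equiv), THF, −78 °C; aq. NH4Cl
Reagents that add atoms: lithium dimethylcuprate, C[Cu-]C.[Li+]
Why: The cuprate acylates selectively at the activated acylal carbonyl (acetone is released) and does not add to the ketone, giving the α-hydroxy methyl ketone with the stereocentre retained.

**Step 14**
Reactants: 17; 18 [2-(1,3-dioxolan-2-yl)ethyl]triphenylphosphonium bromide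
Product: 19 tert-butyl (3R,4Z)-3-hydroxy-4-methyl-6-(1,3-dioxolan-2-yl)hex-4-enoate
Conditions: 18 (2.5 equiv), KHMDS (2.3 equiv), THF, 0 °C; add 17 at −78 °C → rt
Reagents that add atoms: none
Why: Wittig olefination of the methyl ketone with a non-stabilised ylide (free OH as alkoxide) favours the cis-oxaphosphetane, placing the ylide chain cis to Ca; I expect Z:E of about 4:1, with the Z isomer separated.

**Step 15**
Reactants: 19
Product: 20 acetate of 19
Conditions: Ac2O, pyridine, DMAP (cat.), CH2Cl2, 0 °C
Reagents that add atoms: acetic anhydride, CC(=O)OC(C)=O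
Why: Acetylation of the allylic β-hydroxy ester (done after the Wittig step to avoid base-induced β-elimination of acetate); Ca retains its configuration.

**Step 16**
Reactants: 20
Product: 21 tert-butyl (3R,4Z)-3-acetoxy-4-methyl-7-oxohept-4-enoate
Conditions: PPTS (0.3 equiv), acetone/H2O 10:1, 50 °C
Reagents that add atoms: water, O
Why: Mild acetal hydrolysis releases the β,γ-unsaturated aldehyde without isomerising the Z-alkene or cleaving the tert-butyl ester.

**Step 17**
Reactants: 21
Product: 22 tert-butyl (3R,4Z)-3-acetoxy-8,8-dichloro-4-methylocta-4,7-dienoate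
Conditions: PPh3 (2 equiv), CCl4 (5 equiv), CH2Cl2, 0 °C → rt
Reagents that add atoms: carbon tetrachloride, ClC(Cl)(Cl)Cl
Why: Ramirez gem-dichloro-olefination under neutral conditions leaves the stereocentre and the Z-alkene intact.

**Step 18**
Reactants: 13; 22
Product: 23 seco-ester with Z-chlorovinyl group (3-OH free, C1′ as tert-butyl ester, side-chain acid as TMSE ester)
Conditions: NiBr2·diglyme (10 mol %), dtbbpy (12 mol %), fac-Ir(ppy)3 (1 mol %), Hantzsch ester (1.5 equiv), 22 (2.5 equiv), DMA, blue LEDs, 25 °C
Reagents that add atoms: none (Hantzsch ester supplies H only)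
Why: Proposed new method: the photoreduced NHPI ester loses CO2 to give the primary C9 radical; Ni(0) adds oxidatively only to the less hindered C–Cl that is trans to the allylic CH2 of the gem-dichloroalkene (Cl cis to H), the radical is captured, and C(sp3)–C(sp2) reductive elimination with retention leaves the remaining Cl cis to C6, i.e. the Z-chloroalkene; the closest known reactions are Ni/photoredox decarboxylative alkenylation of NHPI esters with vinyl halides and Pd-catalysed stereoretentive mono-coupling of 1,1-dichloroalkenes.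

**Step 19**
Reactants: 23
Product: 24 seco-acid (C1′ CO2H free)
Conditions: TMSOTf (4 equiv), 2,6-lutidine (6 equiv), CH2Cl2, 0 °C; then MeOH/aq. NaH2PO4
Reagents that add atoms: none
Why: The same non-protic tert-butyl ester cleavage as step 9, compatible with the acetate, TBS ether, TMSE ester and vinyl chloride.

**Step 20**
Reactants: 24
Product: 25 protected macrolactone
Conditions: 2,4,6-Cl3C6H2COCl, Et3N, THF, rt; then slow addition to DMAP (10 equiv), toluene, 80 °C (2 mM)
Reagents that add atoms: none
Why: Yamaguchi macrolactonisation closes the 14-membered ring at the only free OH (C3–OH, the target's lactone-bearing ring carbon, Cb), with no change at any stereocentre.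

**Step 21**
Reactants: 25
Product: 26 target
Conditions: TBAF (8 equiv), AcOH (8 equiv), THF, 0 °C → rt; pH 4 work-up
Reagents that add atoms: none
Why: Buffered fluoride removes the TBS ether and the TMSE ester in one operation, leaving the acetate, the lactone, the chloroalkene and all stereocentres intact.

## Compound list
1 | D-glucurono-6,3-lactone (anomeric mixture) | OC1O[C@@H]2[C@H](O)C(=O)O[C@@H]2[C@H]1O | starting material
2 | 1,2-O-thiocarbonyl lactone | S=C1O[C@H]2O[C@@H]3[C@H](O)C(=O)O[C@@H]3[C@H]2O1 | intermediate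
3 | glycal lactone (5-OH) | C1=C[C@H]2OC(=O)[C@@H](O)[C@H]2O1 | intermediate
4 | 5-O-TBS glycal lactone | C1=C[C@H]2OC(=O)[C@@H](O[Si](C)(C)C(C)(C)C)[C@H]2O1 | intermediate
5 | tert-butyl acrylate | C=CC(=O)OC(C)(C)C | starting material
6 | C1 propanoate lactone | CC(C)(C)OC(=O)CC[C@@H]1C[C@H]2OC(=O)[C@@H](O[Si](C)(C)C(C)(C)C)[C@H]2O1 | intermediate
7 | lactol (C6 epimer mixture) | CC(C)(C)OC(=O)CC[C@@H]1C[C@H]2OC(O)[C@@H](O[Si](C)(C)C(C)(C)C)[C@H]2O1 | intermediate
8 | vinyl carbinol silyl ether, 3-OH free | O[C@@H]2C[C@@H](CCC(=O)OC(C)(C)C)O[C@@H]2[C@H](O[Si](C)(C)C(C)(C)C)C=C | intermediate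
9 | 3-methylbut-3-enoic acid | C=C(C)CC(=O)O | starting material
10 | TMSE 3-methylbut-3-enoate | C=C(C)CC(=O)OCC[Si](C)(C)C | intermediate
11 | E-side-chain CM product | O[C@@H]2C[C@@H](CCC(=O)OC(C)(C)C)O[C@@H]2[C@H](O[Si](C)(C)C(C)(C)C)/C=C(\C)CC(=O)OCC[Si](C)(C)C | intermediate
12 | acid | O[C@@H]2C[C@@H](CCC(=O)O)O[C@@H]2[C@H](O[Si](C)(C)C(C)(C)C)/C=C(\C)CC(=O)OCC[Si](C)(C)C | intermediate
13 | NHPI ester | O[C@@H]2C[C@@H](CCC(=O)ON3C(=O)c4ccccc4C3=O)O[C@@H]2[C@H](O[Si](C)(C)C(C)(C)C)/C=C(\C)CC(=O)OCC[Si](C)(C)C | intermediate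
14 | (R)-malic acid | OC(=O)C[C@@H](O)C(=O)O | starting material
15 | dioxolanone acid | CC1(C)O[C@H](CC(=O)O)C(=O)O1 | intermediate
16 | dioxolanone tert-butyl ester | CC1(C)O[C@H](CC(=O)OC(C)(C)C)C(=O)O1 | intermediate
17 | hydroxy ketone | CC(=O)[C@H](O)CC(=O)OC(C)(C)C | intermediate
18 | [2-(1,3-dioxolan-2-yl)ethyl]triphenylphosphonium bromide | [Br-].C1COC(O1)CC[P+](c1ccccc1)(c1ccccc1)c1ccccc1 | starting material
19 | Z-alkene acetal alcohol | O=C(OC(C)(C)C)C[C@@H](O)/C(C)=C\CC1OCCO1 | intermediate
20 | acetate | O=C(OC(C)(C)C)C[C@@H](OC(C)=O)/C(C)=C\CC1OCCO1 | intermediate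
21 | aldehyde | O=C(OC(C)(C)C)C[C@@H](OC(C)=O)/C(C)=C\CC=O | intermediate
22 | gem-dichloroalkene | O=C(OC(C)(C)C)C[C@@H](OC(C)=O)/C(C)=C\CC=C(Cl)Cl | intermediate
23 | coupled Z-chloroalkene ester | O[C@@H]2C[C@@H](CC/C(Cl)=C/C/C=C(/C)[C@H](OC(C)=O)CC(=O)OC(C)(C)C)O[C@@H]2[C@H](O[Si](C)(C)C(C)(C)C)/C=C(\C)CC(=O)OCC[Si](C)(C)C | intermediate
24 | seco-acid | O[C@@H]2C[C@@H](CC/C(Cl)=C/C/C=C(/C)[C@H](OC(C)=O)CC(=O)O)O[C@@H]2[C@H](O[Si](C)(C)C(C)(C)C)/C=C(\C)CC(=O)OCC[Si](C)(C)C | intermediate
25 | protected macrolactone | CC(=O)O[C@@H]1CC(=O)O[C@@H]2C[C@@H](CC/C(Cl)=C/C/C=C\1C)O[C@@H]2[C@H](O[Si](C)(C)C(C)(C)C)/C=C(\C)CC(=O)OCC[Si](C)(C)C | intermediate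
26 | target | CC(=O)O[C@@H]1CC(=O)O[C@@H]2C[C@@H](CC/C(Cl)=C/C/C=C\1C)O[C@@H]2[C@H](O)/C=C(\C)CC(=O)O | target

## Totals
Total steps: 21. Longest linear sequence: 13 (steps 1–6, 8–10, 18–21).

## Three steps most likely to fail
1. **Step 18 (proposed new step: stereoretentive mono-alkylation of the gem-dichloroalkene).** Risks are C–Cl oxidative addition being too slow for Ni/dtbbpy, double coupling, and hydrodecarboxylation.
   Fallback (known chemistry, different approach): convert acid 12 to the primary iodide by Barton photodecarboxylative iodination, make the alkylzinc (Zn, LiCl), and couple it with 22 under Pd(PtBu3)2 Negishi conditions. That reaction is known to substitute the E-chloride of 1,1-dichloroalkenes with retention, giving the same Z-chloroalkene.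
2. **Step 14 (Z-selectivity of the ketone Wittig).** Non-stabilised ylides with methyl ketones can give poor Z:E ratios.
   Fallback: Peterson olefination of a silyl-protected 17 with the α-silyl carbanion, separating the β-hydroxysilane diastereomers and eliminating with acid or base to give either alkene geometry stereospecifically.
3. **Step 4 (HAT–Giese on the bicyclic glycal, together with the Corey–Winter glycal in step 2).** The glycal may be labile, or HAT may be incomplete or non-selective.
   Fallback replacing steps 2–4: Fischer methyl glycosidation of 1, Barton–McCombie removal of the 2-OH, acetolysis and HBr to the 2-deoxy glycosyl bromide, then photoredox Giese with tert-butyl acrylate (Ir/Hantzsch ester), followed by 5-O-TBS protection. The exo attack anti to the lactone again sets C1.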